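In a one-step world substrate decays with one time constant, and what it loses stands as target. This flask is richer. I have followed it so far as the gamma run, and zeta is the same charge run warmer.

common to all: substrate 0.050 M; gas phase 6.2 mM (held); impurity 3.6 mM

| run | free catalyst | temperature | remark | time |
|---|---|---|---|---|
| gamma | 5 mM | 25 °C | the very flask that is asked about, followed so far |  |
| zeta | 5 mM | 31 °C | run made earlier |  |
| flask | 5.0 mM | 25 °C |  | 6.0 d |

| run | time / d | target / % | substrate / % |
|---|---|---|---|
| gamma | 0.625 | 18.4 | 80.6 |
| gamma | 1.25 | 32.4 | 65.4 |
| gamma | 2.00 | 44.0 | 50.0 |
| gamma | 3.00 | 53.2 | 33.7 |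
| gamma | 4.00 | 58.8 | 23.3 |
| zeta | 0.625 | 23.5 | 74.8 |
| zeta | 1.25 | 39.5 | 54.9 |
| zeta | 2.00 | 52.4 | 36.4 |
| zeta | 3.00 | 61.3 | 20.7 |
| zeta | 4.00 | 65.9 | 11.7 |

(standard deviation of a reading: 0.3 percentage points)

- south: at 6.0 d raise the temperature by 25 K, then wait 40 h
- east: change nothing and wait 40 h more
- south-east: at 6.0 d add free catalyst, 100% of the amount charged, then wait 40 h
- north: at 6.0 d take out 90% of the target then present, then wait 40 h

- at the start none of the gas is dissolved
- removed target is counted in
- the earlier runs were read with a standard deviation of 0.3 percentage points
- on the list of suspects stand: target + free catalyst <-> isomer of the product + free catalyst; substrate + dissolved gas + free catalyst -> free catalyst + target; free catalyst + impurity -> spent catalyst; gas phase <-> dissolved gas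
- additions bring no volume worth counting

1. target, in percent of the substrate first charged, at 6.0 d
2. the option that brings most further target ("none" if no option brings more than 2 percentage points) (south / east / south-east / north / none)
3. target present, with what was taken out counted in, in percent of the substrate first charged, after east
4. target present, with what was taken out counted in, in percent of the substrate first charged, after north

The first instants belong to the catalyst. On the list of suspects, one impurity takes one free catalyst into spent catalyst. The impurity charge is 72.0% of the catalyst charge, less than it, so impurity is the limiting reagent of that step. So 28.0% of the catalyst charge stays free, and I call this fraction the surviving share. The readings place this early. In gamma the decay constant of substrate reads 0.345 d⁻¹ up to the first reading and 0.369 d⁻¹ between the last two. It has not fallen, so I take the poisoning as finished before 0.625 d.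

In the middle the surviving share works steadily. In gamma substrate falls pseudo-first-order, with a time constant I read as 2.71 d. But on the list of suspects the same free catalyst also turns target into isomer. In gamma the share missing from substrate and target, which I book as isomer, reads 13.1% at 3.00 d and 17.9% at 4.00 d, a pace of 0.0480 d⁻¹ of the substrate charge.

For the end I carry both lines forward. My reckoning at 6.0 d gives substrate 11.1%, isomer 27.5% and target 61.4%. Substrate then feeds target at 0.0411 d⁻¹ of the substrate charge, less than the pace of isomer, so by my reckoning target has stopped rising. I expect no gain from east. South-east lifts free catalyst to 128% of the catalyst charge and hurries both steps, so I expect a loss. Heat and removal I do not reckon here.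

The forecast stands above my figure, with 65.8% now, 68.1% after east and 80.3% after north, and it picks north because “Removing target pulls isomer back”.

The flask gives 61.2% at 6.0 d. The best option is south, which brings 33 percentage points, more than any other, while south-east brings −6.6 points, east ends at 60.0% and north at 70.5%.

    target + free catalyst ⇌ isomer of the product + free catalyst, rate k1*[free catalyst]*[target] forward; the back reaction follows from the equilibrium constant (K = 0.910, k = 0.00120 M⁻¹ s⁻¹, Ea = 74.0 kJ mol⁻¹, ΔH = −90.0 kJ mol⁻¹)
    substrate + dissolved gas + free catalyst → free catalyst + target (k = 0.540 M⁻² s⁻¹, Ea = 52.0 kJ mol⁻¹)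
    free catalyst + impurity → spent catalyst (k = 0.0860 M⁻¹ s⁻¹, Ea = 59.0 kJ mol⁻¹)
    gas phase ⇌ dissolved gas, rate k4*(csat - [dissolved gas]) (kL = 1.80 × 10⁻⁴ s⁻¹)
    (constants at 25 °C)

At 0.600 d the flask holds free catalyst at 28.0% and spent catalyst at 72.0% of the catalyst charge, with impurity at 0.0546% of its own, and the surviving share I reckoned is 28.0%. A neighbour flask, the same but for its impurity, has impurity at 44.0% of the catalyst charge, so its surviving share is 56.0%. At 6.00 d that neighbour holds free catalyst at 56.0% of the catalyst charge, with target 56.0%, isomer 42.8% and substrate 1.23% of the substrate charge.

All runs were computed with made-up constants, noise included.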